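The oxolane is numbered O1, C2 (aryl), C3 (CH2OH, C9), C4 (aroyl, carbonyl C7'), C5, and everything rests on cutting C3–C4. This bond joins two identical syringyl C6–C3 halves at carbons of like polarity, in the middle of the 1,4-dioxygenated chain O–C9–C3–C4–C7'=O. In the key step Cp2TiCl turns the oxirane carbon C3 into a radical that closes the ring 5-exo onto a styrene, and TEMPO caps the benzylic C7' radical. One operation gives C3–C4, the oxolane, both new ring stereocentres and the C7'–O bond. The precursor is an open-chain epoxy cinnamyl ether, and both of its halves come from one allylic alcohol.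

Key step: step 6

Remark: C7' arises in step 6 as a mixture of epimers and is written without configuration in 9 and 10. It becomes the carbonyl carbon in step 7.

Step 1
Reactants: 1 syringaldehyde (4-hydroxy-3,5-dimethoxybenzaldehyde)
Product: 2 4-(benzyloxy)-3,5-dimethoxybenzaldehyde
Conditions: BnBr, K2CO3, DMF, 60 °C
Reagents that add atoms: benzyl bromide BrCc1ccccc1
Why: Williamson ether synthesis, in which the phenoxide of 1 displaces bromide by SN2 and the acidic phenol is masked for the organometallic and radical steps.

Step 2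
Reactants: 2 4-(benzyloxy)-3,5-dimethoxybenzaldehyde
Product: 3 racemic 1-[4-(benzyloxy)-3,5-dimethoxyphenyl]prop-2-en-1-ol
Conditions: CH2=CHMgBr, THF, 0 °C; then sat. aq. NH4Cl
Reagents that add atoms: vinylmagnesium bromide C=C[Mg]Br
Why: Grignard 1,2-addition to the aldehyde, which forms the carbinol centre as a racemate that step 3 resolves.

Step 3
Reactants: 3 racemic 1-[4-(benzyloxy)-3,5-dimethoxyphenyl]prop-2-en-1-ol
Product: 4 (R)-[4-(benzyloxy)-3,5-dimethoxyphenyl][(2S)-oxiran-2-yl]methanol (anti epoxy alcohol)
Conditions: Ti(OiPr)4 (0.15 equiv), diisopropyl D-(−)-tartrate (0.2 equiv), t-BuOOH (0.45 equiv), 4 Å molecular sieves, CH2Cl2, −20 °C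
Reagents that add atoms: tert-butyl hydroperoxide CC(C)(C)OO
Why: Sharpless kinetic resolution, in which the D-(−)-tartrate catalyst epoxidises the (S)-enantiomer of 3 much faster than the (R)-enantiomer and on the face that gives the anti epoxy alcohol, so stopping below half conversion fixes the carbinol centre (future C2) and the oxirane centre by reagent control.

Step 4
Reactants: 3 racemic 1-[4-(benzyloxy)-3,5-dimethoxyphenyl]prop-2-en-1-ol
Product: 5 2-(benzyloxy)-5-[(1E)-3-bromoprop-1-enyl]-1,3-dimethoxybenzene (E cinnamyl bromide)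
Conditions: PBr3 (0.4 equiv), Et2O, 0 °C
Reagents that add atoms: phosphorus tribromide BrP(Br)Br
Why: Allylic substitution with transposition (SN2'/ion-pair pathway) should give the conjugated E primary bromide as the thermodynamic product, and because the carbinol centre is lost the (R)-enantiomer of 3 left over from step 3 can be fed in here as well.

Step 5
Reactants: 4 anti epoxy alcohol; 5 E cinnamyl bromide
Product: 7 (2S)-2-[(R)-[4-(benzyloxy)-3,5-dimethoxyphenyl]{[(2E)-3-[4-(benzyloxy)-3,5-dimethoxyphenyl]prop-2-enyl]oxy}methyl]oxirane (epoxy cinnamyl ether), via sodium alkoxide 6 (not isolated)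
Conditions: NaH, THF–DMF, 0 °C; then 5, Bu4NI (cat.), 0 °C to rt
Reagents that add atoms: none
Why: Williamson ether synthesis, in which the secondary alkoxide 6 displaces the primary allylic bromide by SN2 at low temperature, faster than Payne migration of the neighbouring oxirane, and no stereocentre is touched.

Step 6
Reactants: 7 epoxy cinnamyl ether
Product: 10 {(2S,3R,4R)-2-[4-(benzyloxy)-3,5-dimethoxyphenyl]-4-{[4-(benzyloxy)-3,5-dimethoxyphenyl][(2,2,6,6-tetramethylpiperidin-1-yl)oxy]methyl}oxolan-3-yl}methanol (C7' epimers), via titanoxy radical 8 (not isolated), via benzylic titanium species 9 (not isolated)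
Conditions: Cp2TiCl2, Zn dust, THF, rt (gives Cp2TiCl), added slowly to dilute 7 in THF, rt; then TEMPO, 0 °C; then 1 M aq. HCl, 0 °C
Reagents that add atoms: TEMPO CC1(C)CCCC(C)(C)N1[O]
Why: Proposed new method: Cp2TiCl gives one electron to the oxirane of 7 and the C3–O bond breaks homolytically (Nugent–RajanBabu opening, which gives the more substituted, here secondary, beta-titanoxy radical 8), so C3, an electrophilic carbon in the epoxide, becomes a radical able to bond to the styrene carbon C4 of like polarity. The oxolane closes in the 5-exo-trig mode (C3 onto C4), preferred over 6-endo kinetically and because it leaves the benzylic C7' radical, which a second Cp2TiCl holds as the weakly bound tetravalent titanium species 9. The closest known reaction type is the reductive Cp2TiCl cyclisation of epoxy allyl ethers ended by a proton or iodine quench; only the ending is new, in which TEMPO takes up the trivalent titanium that 9 releases reversibly and couples with the freed benzylic radical, as in the known TEMPO oxidation of alkylboranes and Grignard reagents to alkoxyamines. C3 and C4 are set by the fixed C2 centre in a chair-like Beckwith–Houk transition state: the C2 aryl group lies pseudo-equatorial (C2/C4 trans) and the CH2O–Ti arm on the radical carbon takes the 1,5-cis relation to the styryl carbon, which together give 2,3-trans-3,4-cis, while the oxirane centre of 7 is erased in the planar radical. C7' is not controlled and need not be, since step 7 makes it the carbonyl carbon. The step needs cyclisation to outrun reduction of 8 by a second titanium (which would deoxygenate to the alkene), and this is secured by the slow addition of Cp2TiCl to dilute 7 and by the fast addition of alkyl radicals to a styrene.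

Step 7
Reactants: 10 alkoxyamine (C7' epimers)
Product: 11 [4-(benzyloxy)-3,5-dimethoxyphenyl]{(3R,4R,5S)-5-[4-(benzyloxy)-3,5-dimethoxyphenyl]-4-(hydroxymethyl)oxolan-3-yl}methanone (di-O-benzyl ciwujiatone)
Conditions: mCPBA (1.05 equiv), CH2Cl2, 0 °C
Reagents that add atoms: none
Why: Known oxidative cleavage of benzylic TEMPO ethers, in which N-oxidation and a Cope-type elimination of the hydroxylamine turn C7' into the ketone under nearly neutral conditions, so both C7' epimers converge and C4, now alpha to the carbonyl, keeps its cis relation to C3.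

Step 8
Reactants: 11 di-O-benzyl ciwujiatone
Product: 12 ciwujiatone
Conditions: H2 (1 atm), Pd/C, EtOAc, rt
Reagents that add atoms: none
Why: Catalytic hydrogenolysis under neutral conditions should cleave the two O-benzyl groups, which are far more labile than the ring C2–O1 bond, and should leave the aryl ketone and the epimerisable C4 centre untouched if the uptake is stopped at two equivalents.

Compound list
1 | syringaldehyde | COc1cc(C=O)cc(OC)c1O | starting material
2 | 4-(benzyloxy)-3,5-dimethoxybenzaldehyde | COc1cc(C=O)cc(OC)c1OCc1ccccc1 | intermediate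
3 | racemic 1-[4-(benzyloxy)-3,5-dimethoxyphenyl]prop-2-en-1-ol | C=CC(O)c1cc(OC)c(OCc2ccccc2)c(OC)c1 | intermediate
4 | (R)-[4-(benzyloxy)-3,5-dimethoxyphenyl][(2S)-oxiran-2-yl]methanol | O[C@H](c1cc(OC)c(OCc2ccccc2)c(OC)c1)[C@@H]1CO1 | intermediate
5 | 2-(benzyloxy)-5-[(1E)-3-bromoprop-1-enyl]-1,3-dimethoxybenzene | COc1cc(/C=C/CBr)cc(OC)c1OCc1ccccc1 | intermediate
6 | sodium alkoxide of 4 | [Na+].[O-][C@H](c1cc(OC)c(OCc2ccccc2)c(OC)c1)[C@@H]1CO1 | intermediate
7 | epoxy cinnamyl ether, carbinol carbon R, oxirane carbon S, alkene E | COc1cc(/C=C/CO[C@H](c2cc(OC)c(OCc3ccccc3)c(OC)c2)[C@@H]2CO2)cc(OC)c1OCc1ccccc1 | intermediate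
8 | open-chain secondary C3 radical bearing CH2O–TiCp2Cl, C2 unchanged | COc1cc(/C=C/CO[C@H](c2cc(OC)c(OCc3ccccc3)c(OC)c2)[CH]CO[Ti](Cl)(C2C=CC=C2)C2C=CC=C2)cc(OC)c1OCc1ccccc1 | intermediate
9 | 2,3-trans-3,4-cis oxolane with C7'–TiCp2Cl and C9–O–TiCp2Cl | COc1cc(C([Ti](Cl)(C2C=CC=C2)C2C=CC=C2)[C@H]2CO[C@H](c3cc(OC)c(OCc4ccccc4)c(OC)c3)[C@H]2CO[Ti](Cl)(C2C=CC=C2)C2C=CC=C2)cc(OC)c1OCc1ccccc1 | intermediate
10 | (2S,3R,4R)-oxolane alkoxyamine, C7' epimers | COc1cc(C(ON2C(C)(C)CCCC2(C)C)[C@H]2CO[C@H](c3cc(OC)c(OCc4ccccc4)c(OC)c3)[C@H]2CO)cc(OC)c1OCc1ccccc1 | intermediate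
11 | di-O-benzyl ciwujiatone | COc1cc(C(=O)[C@H]2CO[C@H](c3cc(OC)c(OCc4ccccc4)c(OC)c3)[C@H]2CO)cc(OC)c1OCc1ccccc1 | intermediate
12 | ciwujiatone | COc1cc(C(=O)[C@H]2CO[C@H](c3cc(OC)c(O)c(OC)c3)[C@H]2CO)cc(OC)c1O | target

Total step count: 8. Longest linear sequence: 7 (steps 1, 2, 3, 5, 6, 7, 8).

Steps most likely to fail

1. Step 6. Capture of the benzylic centre by TEMPO may lose to beta-hydride loss from the benzylic titanium species or to hydrogen abstraction from THF. Early reduction of the C3 radical would deoxygenate the epoxide. The fallback uses known reaction types only, sets out from 4 and returns at 11.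
- NaH and propargyl bromide give the epoxy propargyl ether F1.
- Sonogashira coupling (PdCl2(PPh3)2, CuI, Et3N, rt) with 2-(benzyloxy)-5-iodo-1,3-dimethoxybenzene F2 (from 4-iodo-2,6-dimethoxyphenol, BnBr, K2CO3) gives the aryl alkyne F3.
- Reductive Cp2TiCl cyclisation in the 5-exo-dig mode, ended by hydrogen abstraction from THF, gives the 4-benzylidene oxolane F4 with C2/C3 trans.
- Excess 9-BBN first caps the C9 hydroxyl and then hydroborates the exocyclic alkene from the face opposite the C3 arm. This places boron on C7' and hydrogen on C4 cis to H3. NaBO3 then gives the diol F5.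
- MnO2 oxidises only the benzylic alcohol and gives 11.

2. Step 5. Payne migration of the oxirane in the free alkoxide and decomposition of the labile cinnamyl bromide may outrun the etherification. The fallback sets out from 3 and 4 and returns at 7.
- Methyl chloroformate and pyridine convert racemic 3 into the branched allylic methyl carbonate F6.
- Pd(PPh3)4 ionises F6 to the aryl-substituted allyl complex of divalent palladium.
- Tsuji–Trost O-allylation of 4 at the unsubstituted terminus gives the linear E ether 7, with only a transient trace of alkoxide and no bromide.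

3. Step 7. The hydroxylamine released may be oxidised on to an oxoammonium species that attacks the free primary alcohol, and the electron-rich ketone may suffer Baeyer–Villiger insertion. The fallback sets out from 10 and returns at 11.
- Zn in AcOH cleaves the N–O bond reductively to the diol F7, obtained as the C7' epimer mixture.
- MnO2 in CH2Cl2 oxidises the secondary benzylic alcohol selectively to 11.

Further compounds
F1 | step 6 | (2S)-2-{(R)-[4-(benzyloxy)-3,5-dimethoxyphenyl](prop-2-ynyloxy)methyl}oxirane | C#CCO[C@H](c1cc(OC)c(OCc2ccccc2)c(OC)c1)[C@@H]1CO1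
F2 | step 6 | 2-(benzyloxy)-5-iodo-1,3-dimethoxybenzene | COc1cc(I)cc(OC)c1OCc1ccccc1
F3 | step 6 | epoxy 3-arylpropargyl ether, carbinol carbon R, oxirane carbon S | COc1cc(C#CCO[C@H](c2cc(OC)c(OCc3ccccc3)c(OC)c2)[C@@H]2CO2)cc(OC)c1OCc1ccccc1
F4 | step 6 | (2S,3R)-2-aryl-4-benzylidene-3-(hydroxymethyl)oxolane, alkene geometry open | COc1cc(C=C2CO[C@H](c3cc(OC)c(OCc4ccccc4)c(OC)c3)[C@H]2CO)cc(OC)c1OCc1ccccc1
F5 | step 6 | (2S,3R,4R)-2-aryl-4-[aryl(hydroxy)methyl]-3-(hydroxymethyl)oxolane | COc1cc(C(O)[C@H]2CO[C@H](c3cc(OC)c(OCc4ccccc4)c(OC)c3)[C@H]2CO)cc(OC)c1OCc1ccccc1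
F6 | step 5 | racemic 1-[4-(benzyloxy)-3,5-dimethoxyphenyl]prop-2-enyl methyl carbonate | C=CC(OC(=O)OC)c1cc(OC)c(OCc2ccccc2)c(OC)c1
F7 | step 7 | (2S,3R,4R)-2-aryl-4-[aryl(hydroxy)methyl]-3-(hydroxymethyl)oxolane, C7' epimer mixture from 10 | COc1cc(C(O)[C@H]2CO[C@H](c3cc(OC)c(OCc4ccccc4)c(OC)c3)[C@H]2CO)cc(OC)c1OCc1ccccc1
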